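**Retrosynthetic overview**
- The ester carbon is installed last, ortho to the free phenol of ring A (ortho-formylation, Pinnick oxidation, O-methylation).
- Prenyl group ⇒ benzylic chloride + 2-methylprop-1-enylboronate (Suzuki); that benzylic carbon is the former ester carbon of methyl orsellinate.
- Diaryl ether ⇒ methyl orsellinate (free 4-OH) + 2-bromo-3,5-dimethoxybenzaldehyde (Ullmann C–O coupling); the formyl group later becomes CH2OH.
- Methyl orsellinate ⇒ methyl acetoacetate + methyl crotonate: intermolecular Michael addition (key C–C bond), Dieckmann closure, aromatisation.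
- Ring order: ring A is the only ring built (carbocycle in step 1, aromatised in step 2); ring B comes intact from 3,5-dimethoxybenzaldehyde.

Assumption: the target has no stereocentre and no stereogenic double bond, so "single enantiomer" means the achiral compound as drawn.

**Step 1**
Reactants: 1 methyl 3-oxobutanoate (methyl acetoacetate); 2 methyl (E)-but-2-enoate (methyl crotonate)
Product: 4 methyl 6-methyl-2,4-dioxocyclohexane-1-carboxylate, via dimethyl 2-acetyl-3-methylpentanedioate 3 (not isolated)
Conditions: NaOMe (1.1 equiv), MeOH, reflux, 16 h; then 2 M HCl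
Reagents that add atoms: none
Why: Michael addition of the acetoacetate enolate to the crotonate joins the two four-carbon fragments of ring A (the key C–C bond), and the adduct is drawn forward by Dieckmann (intramolecular Claisen) condensation to the stabilised cyclic 1,3-dione enolate; the two new stereocentres form as a racemic, mainly trans pair and are erased in step 2.

**Step 2**
Reactants: 4 methyl 6-methyl-2,4-dioxocyclohexane-1-carboxylate
Product: 6 methyl 2,4-dihydroxy-6-methylbenzoate (methyl orsellinate), via methyl 3-bromo-6-methyl-2,4-dioxocyclohexane-1-carboxylate 5 (not isolated)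
Conditions: Br2 (1.0 equiv), DMF, 0 °C, then 80 °C, 12 h
Reagents that add atoms: none
Why: Oxidative aromatisation by bromination of the enolised 1,3-dione followed by thermal loss of HBr and tautomerisation gives the resorcylate, with the ester retained at 80 °C.

**Step 3**
Reactants: 7 3,5-dimethoxybenzaldehyde
Product: 8 2-bromo-3,5-dimethoxybenzaldehyde
Conditions: NBS (1.05 equiv), MeCN, 0 °C → rt
Reagents that add atoms: N-bromosuccinimide, O=C1CCC(=O)N1Br
Why: Electrophilic aromatic bromination goes to C2, which is ortho and para to the two methoxy groups and less crowded than the position between them.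

**Step 4**
Reactants: 6 methyl 2,4-dihydroxy-6-methylbenzoate (1.2 equiv); 8 2-bromo-3,5-dimethoxybenzaldehyde
Product: 9 methyl 4-(2-formyl-4,6-dimethoxyphenoxy)-2-hydroxy-6-methylbenzoate
Conditions: CuI (10 mol %), picolinic acid (20 mol %), K3PO4 (2 equiv), DMSO, 90 °C, Ar
Reagents that add atoms: none
Why: Copper-catalysed Ullmann-type C–O coupling arylates only the more acidic 4-OH, which has two ortho hydrogens, because the 2-OH is locked in a hydrogen bond to the ester; the ortho-formyl group activates the hindered bromide.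

**Step 5**
Reactants: 9 methyl 4-(2-formyl-4,6-dimethoxyphenoxy)-2-hydroxy-6-methylbenzoate
Product: 10 methyl 2-hydroxy-4-[2-(hydroxymethyl)-4,6-dimethoxyphenoxy]-6-methylbenzoate
Conditions: NaBH4 (1 equiv), MeOH–THF, 0 °C
Reagents that add atoms: none
Why: Chemoselective borohydride reduction takes the aryl aldehyde to the benzylic alcohol while the hydrogen-bonded salicylate ester is inert to NaBH4.

**Step 6**
Reactants: 10 methyl 2-hydroxy-4-[2-(hydroxymethyl)-4,6-dimethoxyphenoxy]-6-methylbenzoate
Product: 11 methyl 4-[2-({[tert-butyl(dimethyl)silyl]oxy}methyl)-4,6-dimethoxyphenoxy]-2-hydroxy-6-methylbenzoate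
Conditions: TBSCl (1.1 equiv), imidazole (2 equiv), CH2Cl2, 0 °C
Reagents that add atoms: tert-butyldimethylsilyl chloride, CC(C)(C)[Si](C)(C)Cl
Why: Silyl ether protection is selective because the primary alcohol is silylated much faster than the chelated, hindered phenol.

**Step 7**
Reactants: 11 methyl 4-[2-({[tert-butyl(dimethyl)silyl]oxy}methyl)-4,6-dimethoxyphenoxy]-2-hydroxy-6-methylbenzoate
Product: 12 methyl 4-[2-({[tert-butyl(dimethyl)silyl]oxy}methyl)-4,6-dimethoxyphenoxy]-2-(methoxymethoxy)-6-methylbenzoate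
Conditions: MOMCl (2 equiv), iPr2NEt (3 equiv), CH2Cl2, 0 → 40 °C
Reagents that add atoms: chloromethyl methyl ether, COCCl
Why: O-alkylation of the phenol with MOMCl (Williamson-type acetal protection) gives a group that cannot migrate to the neighbouring benzylic oxygen and that survives hydride, phosphine and basic cross-coupling conditions.

**Step 8**
Reactants: 12 methyl 4-[2-({[tert-butyl(dimethyl)silyl]oxy}methyl)-4,6-dimethoxyphenoxy]-2-(methoxymethoxy)-6-methylbenzoate
Product: 13 {4-[2-({[tert-butyl(dimethyl)silyl]oxy}methyl)-4,6-dimethoxyphenoxy]-2-(methoxymethoxy)-6-methylphenyl}methanol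
Conditions: LiAlH4 (1.5 equiv), THF, 0 °C → rt; aqueous work-up
Reagents that add atoms: none
Why: Hydride reduction of the di-ortho-substituted benzoate by LiAlH4 gives the benzylic alcohol whose carbon becomes C1 of the prenyl chain, and the silyl ether, MOM acetal and diaryl ether are stable to it.

**Step 9**
Reactants: 13 {4-[2-({[tert-butyl(dimethyl)silyl]oxy}methyl)-4,6-dimethoxyphenoxy]-2-(methoxymethoxy)-6-methylphenyl}methanol
Product: 14 tert-butyl({2-[4-(chloromethyl)-3-(methoxymethoxy)-5-methylphenoxy]-3,5-dimethoxyphenyl}methoxy)dimethylsilane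
Conditions: PPh3 (1.3 equiv) and N-chlorosuccinimide (1.3 equiv) premixed, THF, 0 °C → rt; used directly
Reagents that add atoms: N-chlorosuccinimide, O=C1CCC(=O)N1Cl
Why: Appel-type chlorination with the preformed chlorophosphonium salt converts the benzylic alcohol to the chloride under neutral conditions that spare the acid-labile MOM and TBS groups.

**Step 10**
Reactants: 14 tert-butyl({2-[4-(chloromethyl)-3-(methoxymethoxy)-5-methylphenoxy]-3,5-dimethoxyphenyl}methoxy)dimethylsilane; 15 4,4,5,5-tetramethyl-2-(2-methylprop-1-en-1-yl)-1,3,2-dioxaborolane (1.5 equiv)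
Product: 16 tert-butyl[(2-{3-(methoxymethoxy)-5-methyl-4-(3-methylbut-2-en-1-yl)phenoxy}-3,5-dimethoxyphenyl)methoxy]dimethylsilane
Conditions: PdCl2(dppf) (5 mol %), K2CO3 (3 equiv), THF–H2O 9:1, 70 °C
Reagents that add atoms: none
Why: Suzuki–Miyaura sp3–sp2 coupling (zerovalent palladium inserts readily into the benzylic C–Cl bond) gives ArCH2–CH=CMe2 with the trisubstituted olefin preformed, so no regio- or stereoisomeric prenyl products can arise.

**Step 11**
Reactants: 16 tert-butyl[(2-{3-(methoxymethoxy)-5-methyl-4-(3-methylbut-2-en-1-yl)phenoxy}-3,5-dimethoxyphenyl)methoxy]dimethylsilane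
Product: 17 5-[2-(hydroxymethyl)-4,6-dimethoxyphenoxy]-3-methyl-2-(3-methylbut-2-en-1-yl)phenol
Conditions: HCl (1.25 M in MeOH), THF, rt
Reagents that add atoms: none
Why: Acid-catalysed acetal exchange and desilylation in methanol remove MOM and TBS together, under conditions too mild to cyclise the ortho-prenylphenol to a chroman.

**Step 12**
Reactants: 17 5-[2-(hydroxymethyl)-4,6-dimethoxyphenoxy]-3-methyl-2-(3-methylbut-2-en-1-yl)phenol
Product: 19 2-hydroxy-6-[2-(hydroxymethyl)-4,6-dimethoxyphenoxy]-4-methyl-3-(3-methylbut-2-en-1-yl)benzaldehyde, via ortho-hydroxymethyl phenol 18 (not isolated)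
Conditions: MgCl2 (3 equiv), Et3N (6 equiv), (CH2O)n (8 equiv), MeCN, reflux; then 1 M HCl
Reagents that add atoms: paraformaldehyde (formaldehyde), C=O
Why: In the magnesium-mediated ortho-formylation (Casnati–Skattebøl) the magnesium phenoxide delivers formaldehyde only to its one free ortho position, between OH and OAr, and the resulting alkoxide is oxidised in situ by a second formaldehyde through Oppenauer-type hydride transfer.

**Step 13**
Reactants: 19 2-hydroxy-6-[2-(hydroxymethyl)-4,6-dimethoxyphenoxy]-4-methyl-3-(3-methylbut-2-en-1-yl)benzaldehyde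
Product: 20 2-hydroxy-6-[2-(hydroxymethyl)-4,6-dimethoxyphenoxy]-4-methyl-3-(3-methylbut-2-en-1-yl)benzoic acid
Conditions: NaClO2 (3 equiv), NaH2PO4 (3 equiv), 2-methyl-2-butene (30 equiv), t-BuOH–THF–H2O, 0 °C → rt
Reagents that add atoms: NaClO2 (sodium chlorite), [Na+].[O-]Cl=O
Why: Pinnick oxidation converts the hindered salicylaldehyde to the acid without touching the benzylic alcohol, while the large excess of 2-methyl-2-butene scavenges HOCl and so protects the prenyl olefin and the electron-rich rings.

**Step 14**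
Reactants: 20 2-hydroxy-6-[2-(hydroxymethyl)-4,6-dimethoxyphenoxy]-4-methyl-3-(3-methylbut-2-en-1-yl)benzoic acid
Product: 21 methyl 2-hydroxy-6-[2-(hydroxymethyl)-4,6-dimethoxyphenoxy]-4-methyl-3-(3-methylbut-2-en-1-yl)benzoate (target)
Conditions: MeI (1.5 equiv), KHCO3 (1.5 equiv), DMF, rt
Reagents that add atoms: iodomethane, CI
Why: SN2 O-alkylation of the carboxylate esterifies the di-ortho-substituted acid where acyl substitution would be slow, and KHCO3 is too weak a base to methylate the hydrogen-bonded phenol or the benzylic alcohol.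

**Compound list**
1 | methyl 3-oxobutanoate (methyl acetoacetate) | CC(=O)CC(=O)OC | starting material
2 | methyl (E)-but-2-enoate (methyl crotonate) | C/C=C/C(=O)OC | starting material
3 | dimethyl 2-acetyl-3-methylpentanedioate (racemic diastereomer mixture, not isolated) | COC(=O)CC(C)C(C(C)=O)C(=O)OC | intermediate
4 | methyl 6-methyl-2,4-dioxocyclohexane-1-carboxylate (racemic, 1,6-trans major, largely enolised; stereocentres lost in step 2) | COC(=O)C1C(C)CC(=O)CC1=O | intermediate
5 | methyl 3-bromo-6-methyl-2,4-dioxocyclohexane-1-carboxylate (stereoisomer mixture, not isolated) | COC(=O)C1C(C)CC(=O)C(Br)C1=O | intermediate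
6 | methyl 2,4-dihydroxy-6-methylbenzoate (methyl orsellinate) | COC(=O)c1c(C)cc(O)cc1O | intermediate
7 | 3,5-dimethoxybenzaldehyde | COc1cc(OC)cc(C=O)c1 | starting material
8 | 2-bromo-3,5-dimethoxybenzaldehyde | COc1cc(OC)c(Br)c(C=O)c1 | intermediate
9 | methyl 4-(2-formyl-4,6-dimethoxyphenoxy)-2-hydroxy-6-methylbenzoate | COC(=O)c1c(C)cc(Oc2c(C=O)cc(OC)cc2OC)cc1O | intermediate
10 | methyl 2-hydroxy-4-[2-(hydroxymethyl)-4,6-dimethoxyphenoxy]-6-methylbenzoate | COC(=O)c1c(C)cc(Oc2c(CO)cc(OC)cc2OC)cc1O | intermediate
11 | methyl 4-[2-({[tert-butyl(dimethyl)silyl]oxy}methyl)-4,6-dimethoxyphenoxy]-2-hydroxy-6-methylbenzoate | COC(=O)c1c(C)cc(Oc2c(CO[Si](C)(C)C(C)(C)C)cc(OC)cc2OC)cc1O | intermediate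
12 | methyl 4-[2-({[tert-butyl(dimethyl)silyl]oxy}methyl)-4,6-dimethoxyphenoxy]-2-(methoxymethoxy)-6-methylbenzoate | COCOc1cc(Oc2c(CO[Si](C)(C)C(C)(C)C)cc(OC)cc2OC)cc(C)c1C(=O)OC | intermediate
13 | {4-[2-({[tert-butyl(dimethyl)silyl]oxy}methyl)-4,6-dimethoxyphenoxy]-2-(methoxymethoxy)-6-methylphenyl}methanol | COCOc1cc(Oc2c(CO[Si](C)(C)C(C)(C)C)cc(OC)cc2OC)cc(C)c1CO | intermediate
14 | tert-butyl({2-[4-(chloromethyl)-3-(methoxymethoxy)-5-methylphenoxy]-3,5-dimethoxyphenyl}methoxy)dimethylsilane | COCOc1cc(Oc2c(CO[Si](C)(C)C(C)(C)C)cc(OC)cc2OC)cc(C)c1CCl | intermediate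
15 | 4,4,5,5-tetramethyl-2-(2-methylprop-1-en-1-yl)-1,3,2-dioxaborolane | CC(C)=CB1OC(C)(C)C(C)(C)O1 | starting material
16 | tert-butyl[(2-{3-(methoxymethoxy)-5-methyl-4-(3-methylbut-2-en-1-yl)phenoxy}-3,5-dimethoxyphenyl)methoxy]dimethylsilane | COCOc1cc(Oc2c(CO[Si](C)(C)C(C)(C)C)cc(OC)cc2OC)cc(C)c1CC=C(C)C | intermediate
17 | 5-[2-(hydroxymethyl)-4,6-dimethoxyphenoxy]-3-methyl-2-(3-methylbut-2-en-1-yl)phenol | CC(C)=CCc1c(C)cc(Oc2c(CO)cc(OC)cc2OC)cc1O | intermediate
18 | 2-(hydroxymethyl)-3-[2-(hydroxymethyl)-4,6-dimethoxyphenoxy]-5-methyl-6-(3-methylbut-2-en-1-yl)phenol (as its magnesium salt, not isolated) | CC(C)=CCc1c(C)cc(Oc2c(CO)cc(OC)cc2OC)c(CO)c1O | intermediate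
19 | 2-hydroxy-6-[2-(hydroxymethyl)-4,6-dimethoxyphenoxy]-4-methyl-3-(3-methylbut-2-en-1-yl)benzaldehyde | CC(C)=CCc1c(C)cc(Oc2c(CO)cc(OC)cc2OC)c(C=O)c1O | intermediate
20 | 2-hydroxy-6-[2-(hydroxymethyl)-4,6-dimethoxyphenoxy]-4-methyl-3-(3-methylbut-2-en-1-yl)benzoic acid | CC(C)=CCc1c(C)cc(Oc2c(CO)cc(OC)cc2OC)c(C(=O)O)c1O | intermediate
21 | methyl 2-hydroxy-6-[2-(hydroxymethyl)-4,6-dimethoxyphenoxy]-4-methyl-3-(3-methylbut-2-en-1-yl)benzoate (achiral) | COC(=O)c1c(Oc2c(CO)cc(OC)cc2OC)cc(C)c(CC=C(C)C)c1O | target

**Step count and risks**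
Total steps: 14. Longest linear sequence: 13 (steps 1, 2 and 4–14); step 3 is a one-step side branch.

The three steps most likely to fail, each with a fallback:

The copper-catalysed diaryl ether coupling (step 4) pairs an ester-deactivated phenoxide with an electron-rich bromide flanked by two ortho substituents, so slow turnover or hydrodebromination is possible. The fallback is a metal-free SNAr and sets out from 7. Electrophilic fluorination with Selectfluor (1 equiv, MeCN, rt) gives 2-fluoro-3,5-dimethoxybenzaldehyde F1, separated from a little difluoride. Heating F1 with 6 and Cs2CO3 in DMSO at 120 °C displaces the fluoride, which is activated by the ortho-formyl group, with the 4-phenoxide. The route is rejoined at 9.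

The sp3–sp2 Suzuki coupling (step 10) uses a labile, di-ortho-substituted, electron-rich benzylic chloride that can hydrolyse or ionise before it couples. The fallback avoids both the chloride and palladium and sets out from 13. ClP(O)(OEt)2 with pyridine gives diethyl [4-(2-{[tert-butyl(dimethyl)silyl]oxymethyl}-4,6-dimethoxyphenoxy)-2-(methoxymethoxy)-6-methylphenyl]methyl phosphate F2. Copper-catalysed substitution with 2-methylprop-1-enylmagnesium bromide (CuI 10 mol %, THF, −30 → 0 °C) then installs the side chain; the silyl ether, MOM acetal and aryl ethers tolerate the Grignard reagent. The route is rejoined at 16.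

The ortho-formylation (step 12) must put a carbon into the crowded position between OH and OAr and may stall. The fallback brings the ester in at the full oxidation level by directed ortho-metalation and sets out from 16. n-BuLi (THF, −20 °C) lithiates the only free position ortho to the OMOM group, which is also flanked by the diaryl ether oxygen. Quenching into excess ClCO2Me gives methyl 6-[2-({[tert-butyl(dimethyl)silyl]oxy}methyl)-4,6-dimethoxyphenoxy]-2-(methoxymethoxy)-4-methyl-3-(3-methylbut-2-en-1-yl)benzoate F3. HCl in MeOH then removes MOM and TBS, and the route is rejoined at 21, bypassing 17–20. The main uncertainties of this fallback are competing lithiation between the two methoxy groups of ring B and at the prenyl CH2.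

**Further compounds**
F1 | step 4 | 2-fluoro-3,5-dimethoxybenzaldehyde | COc1cc(OC)c(F)c(C=O)c1
F2 | step 10 | diethyl [4-(2-{[tert-butyl(dimethyl)silyl]oxymethyl}-4,6-dimethoxyphenoxy)-2-(methoxymethoxy)-6-methylphenyl]methyl phosphate | COCOc1cc(Oc2c(CO[Si](C)(C)C(C)(C)C)cc(OC)cc2OC)cc(C)c1COP(=O)(OCC)OCC
F3 | step 12 | methyl 6-[2-({[tert-butyl(dimethyl)silyl]oxy}methyl)-4,6-dimethoxyphenoxy]-2-(methoxymethoxy)-4-methyl-3-(3-methylbut-2-en-1-yl)benzoate | COCOc1c(CC=C(C)C)c(C)cc(Oc2c(CO[Si](C)(C)C(C)(C)C)cc(OC)cc2OC)c1C(=O)OC
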